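Assumption (remark on the chemistry): the target has no stereocentre and the C8–O–C1' ether axis is taken as freely rotating, so no stereocontrol is needed; compounds 1, 4, 7 and 15 are taken as commercial.

## Analysis of the target

- The target is a 1H-isochromen-1-one (isocoumarin). Benzene ring A (C4a, C5, C6, C7, C8, C8a) is fused to the α-pyranone ring C (C1, O2, C3, C4). It carries n-pentyl at C3, a free OH at C6 and an aryloxy group at C8. The aryl ring B (C1'–C6') has OH at C2', OMe at C4' and n-pentyl at C6'.
- There is no stereocentre and the molecule is achiral.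
- Ring A has the orsellinate pattern: oxygen at C6 and C8 (1,3-related) with the C1 carbonyl on C8a between C8 and C4a. Ring B is a 1,2,4-trioxygenated, very electron-rich arene.
- Sensitive groups are the enol lactone of ring C (opened by hydroxide or alkoxide; C3=C4 can be hydrogenated), the oxidation-prone ring B, and three phenolic oxygens that must end in three different states (6-OH, 2'-OH, 4'-OMe) beside the ether oxygen.
- The hard bond is C8–O–C1'. It is a tri-ortho-substituted diaryl ether: C8 lies peri to the C1 carbonyl, and C1' lies between C2'–O and the C6' pentyl group. Any arene C–O coupling must join a 2,6-disubstituted phenol to a crowded, poorly activated carbon.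
- The feature the route exploits: C7–C8(O)–C8a–C4a of ring A are the diene carbons C3–C4(O)–C5–C6 of a 4-oxygenated 2-pyranone, and C5–C6(O) are the two carbons of a ketene acetal. Ring A can therefore be made from a second 2-pyranone ring (ring D) by cycloaddition and loss of its lactone bridge.
- Before that ring change, C8 is not an arene carbon but the β-carbon of an unsaturated lactone, where the hindered C–O bond can form by simple addition–elimination.

## Retrosynthetic reasoning

**22 ⇒ 21.** The last step only frees O2' from a benzyl group. Benzyl is chosen because a free or silylated O2' next to the aryloxy-pyranone of 14 could shift the pyranone or the silyl group between the two catechol oxygens. Benzyl is inert to base and heat and can be removed without touching the 4'-OMe or ring C.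

**21 ⇒ 14 + 17 (key disconnection).** Ring A is cut at C4a–C5 and C6–C7. C5 and C6 with the C6 oxygen come from ketene acetal 17. C7, C8, C8a and C4a are the diene of ring D in the pyrano[4,3-b]pyran-2,5-dione 14. The forward step must add 17 across C3/C8a of ring D (giving 18), extrude the lactone bridge by decarboxylative cycloreversion (giving 19) and aromatize by loss of one silyloxy group (giving 20, then 21). What is gained: ring C, the C3 pentyl chain and the complete C8–O–C1' ether are already in 14, and the 6-OH arrives unprotected and regiodefined. The cut is made here and not at the C8–O bond of the arene because this is the only cut that moves the ether formation off an aromatic carbon.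

**14 ⇒ 6 + 13.** The C4–O bond of ring D (the future C8–O bond) is cut. The forward reaction is a nucleophilic vinylic substitution of the vinylogous acid chloride 6 by the phenoxide of 13. Attack occurs at a planar β-halo-enone carbon, so the two ortho groups of 13 matter far less than in an arene coupling.

**6 ⇒ 5 ⇒ 3 + 4, and 3 ⇒ 1.** Ring D is cut at C4a–C4 and O1–C2. A malonyl unit from the active ester 4 is condensed onto C3/O4 of 4-hydroxy-6-pentyl-2-pyranone 3, and the 4-OH of 5 is then turned into chloride. The pentyl chain of 3 comes from a C–C cut next to the pyranone: the methyl group of 1 is alkylated through dianion 2.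

**13 ⇒ 11 ⇒ 10 ⇒ 9 ⇒ 7.** The C1'–O bond of ring B is traced to a formyl group (via formate 12), which serves as a latent hydroxyl that differs from the other two oxygens from the start. The formyl group is introduced on symmetrical 7 (via iminium salt 8). The para hydroxyl of 9 is methylated first (it is not chelated), and the chelated ortho hydroxyl of 10 is benzylated second. This fixes OH, OMe and O-aryl on ring B without a selectivity problem.

**17 ⇒ 15.** The ketene acetal is the O-silylated enolate 16 of silyl ester 15. A bis-silyl acetal is chosen so that either silyloxy group may leave in the aromatization and the C6 oxygen appears as a free phenol after work-up.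

## Alternatives that were turned down

**Alternative 1:** the textbook route, cutting C8–O on the finished arene.
- Disconnection and forward step: nucleophilic aromatic substitution (or a copper- or palladium-catalysed Ullmann-type coupling) of phenol 13 with methyl 4-(benzyloxy)-2-fluoro-6-(hept-1-yn-1-yl)benzoate A1 to give diaryl ether A2. 6-endo-dig lactonization to ring C and debenzylation would then give 22.
- Why turned down:
  - The ester of A1 has two ortho neighbours and is twisted out of conjugation, and the para benzyloxy group donates into it, so fluoride is poorly activated.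
  - The nucleophile is a 2,6-disubstituted phenoxide. A metal-catalysed version would need reductive elimination to a tri-ortho-substituted ether.
  - A1 is a 1,2,3,5-tetrasubstituted benzene that needs its own regiocontrolled multi-step synthesis.
  - Ring C closure adds a 5-exo versus 6-endo question.
  - The hardest bond would be made by the least favourable reaction, with no saving in steps.

**Alternative 2:** biomimetic dehydrogenative C–O coupling of two nucleophilic partners.
- Disconnection and forward step: anodic or one-electron oxidation joins O8 of 6,8-dihydroxy-3-pentyl-1H-isochromen-1-one A3 to the carbon para to OMe of 3-methoxy-5-pentylphenol A4, giving 22 directly.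
- Why turned down:
  - A4 is oxidized far more easily than A3, and its radical or cation has three reactive ring carbons besides oxygen.
  - O8–H of A3 is hydrogen bonded to C1=O and is the less available hydroxyl; O6 and C–C coupling at C5 or C7 compete.
  - The product, a para-alkoxy catechol monoether, is more oxidizable than either partner, so over-oxidation to quinones is expected.
  - Nothing in the substrates enforces the one required O-to-C union.

**Alternative 3:** Danheiser benzannulation to ring A.
- Disconnection and forward step: the aryl ethynyl ether A5 (made from 13) and methyl 2-(hept-1-yn-1-yl)-4-oxocyclobut-1-ene-1-carboxylate A6 are heated. 4π opening to a vinylketene, [2+2] with A5, a second 4π opening and 6π closure would give salicylate A7, with the aryloxy group meta to the new hydroxyl.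
- Why turned down:
  - The vinylketene from A6 carries the ester on the ketene carbon. It is an acylketene and should react with the ynol ether as a 1-oxadiene, giving 4-pyranones, rather than by [2+2].
  - A6 is a strained, doubly activated acceptor that needs several steps to make.
  - A7 still lacks ring C, so the route is longer than the one chosen.

Key step: step 10

## Route

Step 1
Reactants: 1 4-hydroxy-6-methyl-2H-pyran-2-one
Product: 3 4-hydroxy-6-pentyl-2H-pyran-2-one, via dilithium dianion 2 (not isolated)
Conditions: LiN(iPr)2 (2.3 equiv), THF/DMPU, −78 °C; n-BuI, −78 → 0 °C; then 1 M HCl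
Reagents that add atoms: 1-iodobutane, CCCCI
Why: Double deprotonation (O4–H, then the vinylogous 6-methyl group) gives dianion 2, whose carbanion, the last-formed and most basic site, is alkylated by the primary iodide in an SN2 reaction; this is the established dianion alkylation of 4-hydroxy-6-methyl-2-pyranone.

Step 2
Reactants: 3 4-hydroxy-6-pentyl-2H-pyran-2-one; 4 bis(2,4,6-trichlorophenyl) malonate
Product: 5 4-hydroxy-7-pentyl-2H,5H-pyrano[4,3-b]pyran-2,5-dione
Conditions: 4 (1.0 equiv), PhBr, reflux
Reagents that add atoms: none
Why: Thermal malonylation with the active aryl malonate: C-acylation at the nucleophilic C3 of the 4-hydroxypyranone, then lactonization through O4, builds ring D; this is the standard malonate annulation of 4-hydroxy-2-pyranones and 4-hydroxycoumarins, driven by loss of the aryl oxide leaving groups.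

Step 3
Reactants: 5 4-hydroxy-7-pentyl-2H,5H-pyrano[4,3-b]pyran-2,5-dione
Product: 6 4-chloro-7-pentyl-2H,5H-pyrano[4,3-b]pyran-2,5-dione
Conditions: POCl3, Et3N, ClCH2CH2Cl, 70 °C
Reagents that add atoms: phosphoryl chloride, O=P(Cl)(Cl)Cl
Why: The vinylogous acid is O-phosphorylated and chloride displaces the dichlorophosphate by addition–elimination at C4, as in the conversion of 4-hydroxycoumarins into 4-chlorocoumarins; neither lactone reacts.

Step 4
Reactants: 7 olivetol (5-pentylbenzene-1,3-diol)
Product: 9 2,4-dihydroxy-6-pentylbenzaldehyde, via aryl iminium chloride 8 (not isolated)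
Conditions: POCl3, DMF, 0 → 23 °C; then H2O, 50 °C
Reagents that add atoms: N,N-dimethylformamide, CN(C)C=O; water, O
Why: Vilsmeier–Haack formylation; the two positions ortho/para to the hydroxyls and next to the pentyl group are equivalent by symmetry and are preferred over the carbon between the two hydroxyls, and hydrolysis of iminium salt 8 gives the aldehyde.

Step 5
Reactants: 9 2,4-dihydroxy-6-pentylbenzaldehyde
Product: 10 2-hydroxy-4-methoxy-6-pentylbenzaldehyde
Conditions: MeI (1.05 equiv), K2CO3, acetone, 23 °C
Reagents that add atoms: iodomethane, CI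
Why: Williamson etherification; the para hydroxyl is the more acidic (vinylogous acid) and is free, whereas the ortho hydroxyl is locked in a hydrogen bond to the formyl group, so one equivalent of MeI should methylate O4 only.

Step 6
Reactants: 10 2-hydroxy-4-methoxy-6-pentylbenzaldehyde
Product: 11 2-(benzyloxy)-4-methoxy-6-pentylbenzaldehyde
Conditions: BnBr, K2CO3, DMF, 60 °C
Reagents that add atoms: benzyl bromide, BrCc1ccccc1
Why: Williamson benzylation of the remaining chelated phenol under more forcing conditions; this puts the future 2'-oxygen into a group that cannot migrate and survives base, heat and peracid.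

Step 7
Reactants: 11 2-(benzyloxy)-4-methoxy-6-pentylbenzaldehyde
Product: 13 2-(benzyloxy)-4-methoxy-6-pentylphenol, via aryl formate 12 (not isolated)
Conditions: mCPBA, CH2Cl2, 0 → 23 °C; then K2CO3 (cat.), MeOH, 23 °C
Reagents that add atoms: 3-chloroperoxybenzoic acid, O=C(OO)c1cccc(Cl)c1
Why: Baeyer–Villiger (Dakin-type) oxidation; the electron-rich 2,4-dialkoxyaryl group migrates in preference to hydride to give formate 12, and mild methanolysis frees the phenol that becomes the ether oxygen on C1'.

Step 8
Reactants: 6 4-chloro-7-pentyl-2H,5H-pyrano[4,3-b]pyran-2,5-dione; 13 2-(benzyloxy)-4-methoxy-6-pentylphenol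
Product: 14 4-[2-(benzyloxy)-4-methoxy-6-pentylphenoxy]-7-pentyl-2H,5H-pyrano[4,3-b]pyran-2,5-dione
Conditions: K2CO3, MeCN, 23 → 50 °C
Reagents that add atoms: none
Why: Nucleophilic vinylic substitution (addition–elimination) at C4 of the vinylogous acid chloride, as with 4-chlorocoumarins and phenols; attack on a planar β-chloro-enone carbon tolerates the two ortho groups of 13, and only chloride loss is irreversible, so reversible opening of a lactone by phenoxide should funnel back to 14.

Step 9
Reactants: 15 trimethylsilyl acetate
Product: 17 1,1-bis(trimethylsilyloxy)ethene, via lithium enolate 16 (not isolated)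
Conditions: LiN(iPr)2, THF, −78 °C; then Me3SiCl, −78 → 23 °C; distillation
Reagents that add atoms: chlorotrimethylsilane, C[Si](C)(C)Cl
Why: Kinetic enolization of the silyl ester and O-silylation of the hard enolate oxygen, the usual preparation of ketene bis(silyl) acetals.

Step 10
Reactants: 14 4-[2-(benzyloxy)-4-methoxy-6-pentylphenoxy]-7-pentyl-2H,5H-pyrano[4,3-b]pyran-2,5-dione; 17 1,1-bis(trimethylsilyloxy)ethene
Product: 21 8-[2-(benzyloxy)-4-methoxy-6-pentylphenoxy]-6-hydroxy-3-pentyl-1H-isochromen-1-one, via bridged lactone cycloadduct 18 (not isolated), via dihydroisocoumarin bis(silyl) ketal 19 (not isolated), via aryl silyl ether 20 (not isolated)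
Conditions: 17 (4 equiv), PhMe, 110 °C, sealed tube; then 1 M HCl, THF, 23 °C
Reagents that add atoms: none
Why: Ring D of 14 (O1, C2, C3, C4, C4a, C8a) is a 2-pyranone with the ring C carbonyl C5 on C4a, the pattern of a coumalate, so C8a (β to C5=O, δ to C2=O) is its most electrophilic carbon; the nucleophilic CH2 of 17 bonds there while the acetal carbon closes on C3, an inverse-electron-demand Diels–Alder reaction of the known type that converts 2-pyranones and ketene acetals into oxygenated arenes. Cycloadduct 18 loses the O1–C2 bridge as CO2 by retro-[4+2] to give diene 19, which aromatizes by 1,2-elimination of Me3SiOH across C5–C6 to 20; the acid work-up cleaves the aryl silyl ether to 21, and any 19 that survives is hydrolysed to the dienone tautomer of the same phenol. Ring A is therefore closed as a six-membered carbocycle by an intermolecular [4+2] cycloaddition that forms C4a–C5 and C6–C7 (isocoumarin numbering) together, not by cyclization of a chain. No stereocentre has to be controlled, since the two bridgehead centres of 18 vanish in the cycloreversion. Regioselectivity (oxygen at C6, not C5) follows from the polarity match of the CH2 terminus of 17 with C8a. Periselectivity for ring D over the second 2-pyranone (ring C) is expected because the ring D mode ends at the unsubstituted C3–H, whereas the ring C mode would have to build a quaternary centre at C4a beside the bulky aryloxy group. Substitution of the aryloxy group at C4 is disfavoured because C4 is a donor-substituted vinylogous carbonate carbon and not a diene terminus, and because both enone units are locked s-trans, which denies 17 a cyclic silyl-transfer (Mukaiyama–Michael) pathway and leaves ring closure at C3 as the easy fate of any zwitterion.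

Step 11
Reactants: 21 8-[2-(benzyloxy)-4-methoxy-6-pentylphenoxy]-6-hydroxy-3-pentyl-1H-isochromen-1-one
Product: 22 6-hydroxy-8-(2-hydroxy-4-methoxy-6-pentylphenoxy)-3-pentyl-1H-isochromen-1-one (NP-007099)
Conditions: BCl3, C6HMe5 (pentamethylbenzene), CH2Cl2, −78 °C; then MeOH
Reagents that add atoms: none
Why: Lewis-acid debenzylation with a non-Lewis-basic cation scavenger; at −78 °C BCl3 should cleave the benzyl ether but not the unchelated 4'-methyl ether, the diaryl ether or the lactone, and pentamethylbenzene traps the benzyl cation before it can alkylate ring B, while the C3=C4 bond, at risk under hydrogenolysis, is untouched.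

## Compound list

1 | 4-hydroxy-6-methyl-2H-pyran-2-one | CC1=CC(O)=CC(=O)O1 | starting material
2 | dilithium dianion of 1 (lithium 6-(lithiomethyl)-2-oxo-2H-pyran-4-olate) | [Li+].[Li+].[CH2-]C1=CC([O-])=CC(=O)O1 | intermediate
3 | 4-hydroxy-6-pentyl-2H-pyran-2-one | CCCCCC1=CC(O)=CC(=O)O1 | intermediate
4 | bis(2,4,6-trichlorophenyl) malonate | O=C(CC(=O)Oc1c(Cl)cc(Cl)cc1Cl)Oc1c(Cl)cc(Cl)cc1Cl | starting material
5 | 4-hydroxy-7-pentyl-2H,5H-pyrano[4,3-b]pyran-2,5-dione | CCCCCC1=CC2=C(C(=O)O1)C(O)=CC(=O)O2 | intermediate
6 | 4-chloro-7-pentyl-2H,5H-pyrano[4,3-b]pyran-2,5-dione | CCCCCC1=CC2=C(C(=O)O1)C(Cl)=CC(=O)O2 | intermediate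
7 | olivetol (5-pentylbenzene-1,3-diol) | CCCCCc1cc(O)cc(O)c1 | starting material
8 | N-[(2,4-dihydroxy-6-pentylphenyl)methylidene]-N-methylmethanaminium chloride | CCCCCc1cc(O)cc(O)c1C=[N+](C)C.[Cl-] | intermediate
9 | 2,4-dihydroxy-6-pentylbenzaldehyde | CCCCCc1cc(O)cc(O)c1C=O | intermediate
10 | 2-hydroxy-4-methoxy-6-pentylbenzaldehyde | CCCCCc1cc(OC)cc(O)c1C=O | intermediate
11 | 2-(benzyloxy)-4-methoxy-6-pentylbenzaldehyde | CCCCCc1cc(OC)cc(OCc2ccccc2)c1C=O | intermediate
12 | 2-(benzyloxy)-4-methoxy-6-pentylphenyl formate | CCCCCc1cc(OC)cc(OCc2ccccc2)c1OC=O | intermediate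
13 | 2-(benzyloxy)-4-methoxy-6-pentylphenol | CCCCCc1cc(OC)cc(OCc2ccccc2)c1O | intermediate
14 | 4-[2-(benzyloxy)-4-methoxy-6-pentylphenoxy]-7-pentyl-2H,5H-pyrano[4,3-b]pyran-2,5-dione | CCCCCC1=CC2=C(C(=O)O1)C(Oc1c(OCc3ccccc3)cc(OC)cc1CCCCC)=CC(=O)O2 | intermediate
15 | trimethylsilyl acetate | CC(=O)O[Si](C)(C)C | starting material
16 | lithium 1-(trimethylsilyloxy)ethen-1-olate | [Li+].C=C([O-])O[Si](C)(C)C | intermediate
17 | 1,1-bis(trimethylsilyloxy)ethene | C=C(O[Si](C)(C)C)O[Si](C)(C)C | intermediate
18 | bridged lactone cycloadduct of 14 and 17 (2-oxabicyclo[2.2.2]oct-5-en-3-one core, new bonds C8a–CH2 and C3–C(OSiMe3)2; racemic, relative configuration fixed by the bridge) | CCCCCC1=CC23CC(O[Si](C)(C)C)(O[Si](C)(C)C)C(C(=O)O2)C(Oc2c(OCc4ccccc4)cc(OC)cc2CCCCC)=C3C(=O)O1 | intermediate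
19 | 8-[2-(benzyloxy)-4-methoxy-6-pentylphenoxy]-3-pentyl-6,6-bis(trimethylsilyloxy)-5,6-dihydro-1H-isochromen-1-one | CCCCCC1=CC2=C(C(=O)O1)C(Oc1c(OCc3ccccc3)cc(OC)cc1CCCCC)=CC(O[Si](C)(C)C)(O[Si](C)(C)C)C2 | intermediate
20 | 8-[2-(benzyloxy)-4-methoxy-6-pentylphenoxy]-3-pentyl-6-(trimethylsilyloxy)-1H-isochromen-1-one | CCCCCc1cc2cc(O[Si](C)(C)C)cc(Oc3c(OCc4ccccc4)cc(OC)cc3CCCCC)c2c(=O)o1 | intermediate
21 | 8-[2-(benzyloxy)-4-methoxy-6-pentylphenoxy]-6-hydroxy-3-pentyl-1H-isochromen-1-one | CCCCCc1cc2cc(O)cc(Oc3c(OCc4ccccc4)cc(OC)cc3CCCCC)c2c(=O)o1 | intermediate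
22 | 6-hydroxy-8-(2-hydroxy-4-methoxy-6-pentylphenoxy)-3-pentyl-1H-isochromen-1-one (NP-007099) | CCCCCc1cc2cc(O)cc(Oc3c(O)cc(OC)cc3CCCCC)c2c(=O)o1 | target

## Step count and least certain steps

Total step count: 11 (three branches: steps 1–3, steps 4–7, step 9; union in steps 8 and 10; step 11 to finish).
Longest linear sequence: 7 steps (7 → 9 → 10 → 11 → 13 → 14 → 21 → 22; steps 4, 5, 6, 7, 8, 10, 11).

**Step 10 (key step).**
- What may go wrong: the cycloaddition may be too slow, because the aryloxy donor at C4 raises the LUMO of the ring D diene, so that thermal O-to-C silyl migration or hydrolytic loss of 17 outruns it. Less likely are conjugate addition at C4 with expulsion of the aryloxide, and cycloaddition on the ring C diene.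
- Fallback (benzannulation first, ether formation on the arene): it sets out from 6 and 13 and rejoins the route at 22.
  - Chloride 6, a more electron-poor diene, is heated with commercial 1,1-diethoxyethene (C=C(OCC)OCC) to give 8-chloro-6-ethoxy-3-pentyl-1H-isochromen-1-one F1.
  - BBr3 in CH2Cl2 cleaves the ethyl ether to 8-chloro-6-hydroxy-3-pentyl-1H-isochromen-1-one F2.
  - Benzylation (BnBr, K2CO3, DMF) gives 6-(benzyloxy)-8-chloro-3-pentyl-1H-isochromen-1-one F3.
  - An Ullmann ether coupling of F3 with 13 (CuI, N,N-dimethylglycine, Cs2CO3, dioxane, 100 °C), assisted by the ortho lactone carbonyl, gives 6-(benzyloxy)-8-[2-(benzyloxy)-4-methoxy-6-pentylphenoxy]-3-pentyl-1H-isochromen-1-one F4.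
  - The conditions of step 11 with a doubled charge of BCl3 remove both benzyl groups to give 22.

**Step 8.**
- What may go wrong: substitution by the 2,6-disubstituted phenoxide may be slow, so that opening of the ring D enol lactone at C2 and hydrolysis of the vinylogous acid chloride by traces of water take over.
- Fallback (make the hindered C–O bond on a two-carbon electrophile and close ring D afterwards): it sets out from 13 and 3 and rejoins the route at 14.
  - The potassium phenoxide of 13 (KH, THF) adds to trichloroethylene (ClC=C(Cl)Cl) to give 1-(benzyloxy)-2-{[(E)-1,2-dichloroethenyl]oxy}-5-methoxy-3-pentylbenzene F5.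
  - n-BuLi (2.2 equiv, −78 °C) converts F5 by elimination and chlorine–lithium exchange into lithium [2-(benzyloxy)-4-methoxy-6-pentylphenoxy]acetylide F6.
  - Methyl chloroformate traps F6 as methyl 3-[2-(benzyloxy)-4-methoxy-6-pentylphenoxy]prop-2-ynoate F7.
  - Conjugate addition of C3 of pyranone 3 to the oxygen-bearing alkyne carbon of F7 and lactonization through O4 (Et3N or ZnCl2, PhMe, heat) closes ring D with the aryloxy group already in place and gives 14.

**Step 2.**
- What may go wrong: over-annulation, since product 5 is itself a 4-hydroxy-2-pyranone with a free C3 position and can take up a second malonyl unit; thermal degradation at the temperature needed is also possible.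
- Fallback (stepwise construction of ring D): it sets out from 3 and rejoins the route at 5.
  - Acetic acid, DCC and DMAP acylate O4 of 3, and DMAP then moves the acetyl group to C3 (the usual O-to-C acyl shift of 4-acyloxy-2-pyranones), giving 3-acetyl-4-hydroxy-6-pentyl-2H-pyran-2-one F8.
  - NaH and diethyl carbonate (THF, reflux) effect a Claisen condensation at the acetyl methyl group, and the resulting β-keto ester lactonizes onto O4 to give 5.

## Further compounds

F1 | step 10 | 8-chloro-6-ethoxy-3-pentyl-1H-isochromen-1-one | CCCCCc1cc2cc(OCC)cc(Cl)c2c(=O)o1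
F2 | step 10 | 8-chloro-6-hydroxy-3-pentyl-1H-isochromen-1-one | CCCCCc1cc2cc(O)cc(Cl)c2c(=O)o1
F3 | step 10 | 6-(benzyloxy)-8-chloro-3-pentyl-1H-isochromen-1-one | CCCCCc1cc2cc(OCc3ccccc3)cc(Cl)c2c(=O)o1
F4 | step 10 | 6-(benzyloxy)-8-[2-(benzyloxy)-4-methoxy-6-pentylphenoxy]-3-pentyl-1H-isochromen-1-one | CCCCCc1cc2cc(OCc3ccccc3)cc(Oc3c(OCc4ccccc4)cc(OC)cc3CCCCC)c2c(=O)o1
F5 | step 8 | 1-(benzyloxy)-2-{[(E)-1,2-dichloroethenyl]oxy}-5-methoxy-3-pentylbenzene | CCCCCc1cc(OC)cc(OCc2ccccc2)c1O/C(Cl)=C\Cl
F6 | step 8 | lithium [2-(benzyloxy)-4-methoxy-6-pentylphenoxy]acetylide | [Li]C#COc1c(OCc2ccccc2)cc(OC)cc1CCCCC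
F7 | step 8 | methyl 3-[2-(benzyloxy)-4-methoxy-6-pentylphenoxy]prop-2-ynoate | COC(=O)C#COc1c(OCc2ccccc2)cc(OC)cc1CCCCC
F8 | step 2 | 3-acetyl-4-hydroxy-6-pentyl-2H-pyran-2-one | CCCCCC1=CC(O)=C(C(C)=O)C(=O)O1
A1 | alternative 1 | methyl 4-(benzyloxy)-2-fluoro-6-(hept-1-yn-1-yl)benzoate | CCCCCC#Cc1cc(OCc2ccccc2)cc(F)c1C(=O)OC
A2 | alternative 1 | methyl 4-(benzyloxy)-2-[2-(benzyloxy)-4-methoxy-6-pentylphenoxy]-6-(hept-1-yn-1-yl)benzoate | CCCCCC#Cc1cc(OCc2ccccc2)cc(Oc2c(OCc3ccccc3)cc(OC)cc2CCCCC)c1C(=O)OC
A3 | alternative 2 | 6,8-dihydroxy-3-pentyl-1H-isochromen-1-one | CCCCCc1cc2cc(O)cc(O)c2c(=O)o1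
A4 | alternative 2 | 3-methoxy-5-pentylphenol | CCCCCc1cc(O)cc(OC)c1
A5 | alternative 3 | 1-(benzyloxy)-2-(ethynyloxy)-5-methoxy-3-pentylbenzene | C#COc1c(OCc2ccccc2)cc(OC)cc1CCCCC
A6 | alternative 3 | methyl 2-(hept-1-yn-1-yl)-4-oxocyclobut-1-ene-1-carboxylate | COC(=O)C1=C(C#CCCCCC)CC1=O
A7 | alternative 3 | methyl 2-[2-(benzyloxy)-4-methoxy-6-pentylphenoxy]-6-(hept-1-yn-1-yl)-4-hydroxybenzoate | CCCCCC#Cc1cc(O)cc(Oc2c(OCc3ccccc3)cc(OC)cc2CCCCC)c1C(=O)OC
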